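**Retrosynthetic overview**

1. Target 27 ⇐ benzyl ether 25 (hydrogenolysis, then re-oxidation of the hydroquinone).
2. Quinone ring of 25 ⇐ four-membered ring: the arc C(=O)–C(OAr)=C(CH2CH2Ar)–C(=O) is a cyclobut-3-ene-1,2-dione, and the MeO–C=CH pair is a (Z)-2-methoxyvinyl group added to one carbonyl carbon. Thermal 4π opening and 6π closure expand four to six; Ag2O then gives the quinone.
3. Enabling feature: the quinone shares only one C=C with the 18-membered ring (the carbon bearing the ring-C aryloxy oxygen and the carbon bearing the ring-A CH2CH2 arm), and its carbonyls are para. That C=C plus both carbonyl carbons can therefore sit as a squarate-derived four-membered ring inside the intact macrocycle, and the aryloxy oxygen (vinylogous ester) steers the vinyllithium to the carbonyl that must receive the two new carbons.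
4. Macrocyclic cyclobutenedione 17 ⇐ fluoride-triggered vinylogous macro-esterification of chlorocyclobutenedione 16 ⇐ Grignard reagent + diisopropyl squarate. Open chain ⇐ Chan–Lam diaryl ether (rings A–B) and Wittig/hydrogenation bibenzyl (rings B–C).
5. Ring order: arene rings A (1,4-phenylene), B (the ring with OH) and C (1,3-phenylene) and the four-membered ring are bought; the 18-membered ring is closed in step 10; the six-membered quinone ring is formed last, in step 13.

Key step: step 13

Assumption: the SMILES has no stereocentre and no configured double bond, and the 18-membered ring is taken as conformationally mobile, so the target is achiral and no enantiocontrol is needed.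

**Route**

Step 1
Reactants: 1 4-(benzyloxy)-3-hydroxybenzaldehyde; 2 [4-(2-hydroxyethyl)phenyl]boronic acid
Product: 3 4-(benzyloxy)-3-[4-(2-hydroxyethyl)phenoxy]benzaldehyde
Conditions: Cu(OAc)2 (20 mol %), pyridine, 4 Å MS, O2 (1 atm), CH2Cl2, rt
Reagents that add atoms: none
Why: Chan–Lam oxidative O-arylation couples a phenol with an arylboronic acid at room temperature and should tolerate the aldehyde, the benzyl ether and the much less reactive primary alcohol.

Step 2
Reactants: 4 3-hydroxybenzyl alcohol
Product: 5 (3-hydroxybenzyl)triphenylphosphonium bromide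
Conditions: Ph3P·HBr, MeCN, reflux
Reagents that add atoms: triphenylphosphine hydrobromide, [Br-].[PH+](c1ccccc1)(c1ccccc1)c1ccccc1
Why: Benzylic alcohols are converted directly into benzylphosphonium bromides by this reagent (benzylic bromide formed in situ, then SN2 quaternisation), and the phenol is not touched.

Step 3
Reactants: 3 4-(benzyloxy)-3-[4-(2-hydroxyethyl)phenoxy]benzaldehyde; 5 (3-hydroxybenzyl)triphenylphosphonium bromide
Product: 7 3-[2-[4-(benzyloxy)-3-[4-(2-hydroxyethyl)phenoxy]phenyl]ethenyl]phenol (E/Z mixture), via phosphonium ylide 6 (not isolated)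
Conditions: 5, KOtBu (2.2 equiv), THF, 0 °C; then 3, 0 °C → rt; aq NH4Cl
Reagents that add atoms: none
Why: Wittig olefination with the semi-stabilised benzylic ylide (generated as its phenoxide by two equivalents of base) forms the stilbene as an E/Z mixture, which does not matter because the double bond is saturated in step 4.

Step 4
Reactants: 7 stilbene phenol (E/Z mixture)
Product: 8 3-[2-[4-(benzyloxy)-3-[4-(2-hydroxyethyl)phenoxy]phenyl]ethyl]phenol
Conditions: H2 (1 atm), 10% Pd/C, 2,2'-bipyridyl (0.5 equiv), EtOAc–MeOH, rt
Reagents that add atoms: none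
Why: Heterogeneous hydrogenation over Pd/C poisoned with a nitrogen base should saturate the stilbene C=C while hydrogenolysis of the phenolic benzyl ether is suppressed.

Step 5
Reactants: 8 bibenzyl phenol alcohol
Product: 9 3-[2-[4-(benzyloxy)-3-[4-(2-bromoethyl)phenoxy]phenyl]ethyl]phenol
Conditions: CBr4, PPh3, CH2Cl2, 0 °C
Reagents that add atoms: carbon tetrabromide, BrC(Br)(Br)Br
Why: Appel bromination converts the primary alcohol into the bromide by SN2 displacement of an alkoxyphosphonium ion, a pathway that is not open to the phenol.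

Step 6
Reactants: 9 bromide phenol
Product: 10 [3-[2-[4-(benzyloxy)-3-[4-(2-bromoethyl)phenoxy]phenyl]ethyl]phenoxy]triisopropylsilane
Conditions: TIPSOTf, 2,6-lutidine, CH2Cl2, 0 °C
Reagents that add atoms: triisopropylsilyl triflate, CC(C)[Si](OS(=O)(=O)C(F)(F)F)(C(C)C)C(C)C
Why: O-silylation gives an aryl silyl ether that should survive Grignard chemistry and aqueous acid yet is cleaved by fluoride, and the non-nucleophilic base spares the alkyl bromide.

Step 7
Reactants: 10 bromide TIPS ether; 11 diisopropyl squarate
Product: 14 3-isopropoxy-4-[2-[4-[2-(benzyloxy)-5-[2-[3-(triisopropylsilyloxy)phenyl]ethyl]phenoxy]phenyl]ethyl]cyclobut-3-ene-1,2-dione, via Grignard reagent 12 (not isolated), via hydroxycyclobutenone 13 (not isolated)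
Conditions: Mg, THF, rt; then 11, THF, −78 °C; aq NH4Cl; then 12 N HCl (cat.), CH2Cl2, rt
Reagents that add atoms: none
Why: Liebeskind–Moore squarate chemistry, in which the primary Grignard reagent adds 1,2 to one carbonyl of the squarate diester and acid then ionises the tertiary carbinol with loss of isopropanol (1,3-oxygen transposition) to the 3-alkyl-4-alkoxycyclobutenedione, so the racemic carbinol centre of 13 is destroyed.

Step 8
Reactants: 14 isopropoxycyclobutenedione
Product: 15 3-hydroxy-4-[2-[4-[2-(benzyloxy)-5-[2-[3-(triisopropylsilyloxy)phenyl]ethyl]phenoxy]phenyl]ethyl]cyclobut-3-ene-1,2-dione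
Conditions: 6 N HCl, THF, rt
Reagents that add atoms: water, O
Why: Acid hydrolysis of the vinylogous isopropyl ester (addition–elimination of water) gives the vinylogous acid under conditions that aryl TIPS and benzyl ethers should tolerate.

Step 9
Reactants: 15 hydroxycyclobutenedione
Product: 16 3-chloro-4-[2-[4-[2-(benzyloxy)-5-[2-[3-(triisopropylsilyloxy)phenyl]ethyl]phenoxy]phenyl]ethyl]cyclobut-3-ene-1,2-dione
Conditions: (COCl)2, DMF (cat.), CH2Cl2, 0 °C → rt
Reagents that add atoms: oxalyl chloride, O=C(Cl)C(=O)Cl
Why: Vilsmeier-type activation converts the vinylogous carboxylic acid into the vinylogous acid chloride, the standard access to 3-chlorocyclobutenediones.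

Step 10
Reactants: 16 chlorocyclobutenedione
Product: 17 macrocyclic 3-aryloxy-4-alkylcyclobut-3-ene-1,2-dione (18-membered ring closed through the ring-C oxygen; OBn on ring B)
Conditions: CsF (3 equiv), 18-crown-6 (cat.), MeCN, 50 °C, syringe-pump addition of 16 (final 1 mM)
Reagents that add atoms: none
Why: Fluoride-triggered desilylative acylation, in which CsF releases the ring-C phenoxide and this attacks the chlorine-bearing ring carbon by addition–elimination (a vinylogous esterification of macrolactonisation type) under high dilution.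

Step 11
Reactants: 18 methyl vinyl ether
Product: 20 (Z)-1-bromo-2-methoxyethene, via dibromide 19 (not isolated)
Conditions: Br2, CH2Cl2, −78 °C; then PhNEt2, 90 °C, distil
Reagents that add atoms: bromine, BrBr
Why: Bromine addition to the enol ether followed by amine-mediated E2 dehydrobromination is the established route to the ethoxy analogue and favours the (Z)-bromide, the isomer that undergoes clean Br/Li exchange.

Step 12
Reactants: 17 macrocyclic cyclobutenedione; 20 (Z)-1-bromo-2-methoxyethene
Product: 22 macrocyclic 4-hydroxy-4-[(Z)-2-methoxyvinyl]cyclobut-2-en-1-one (racemic; carbinol carbon next to the aryloxy-bearing ring carbon), via vinyllithium 21 (not isolated)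
Conditions: 20, n-BuLi, THF, −78 °C; then 17, THF, −78 °C; pH 7 buffer, −78 °C → 0 °C; used crude
Reagents that add atoms: none
Why: Br/Li exchange gives the chelation-stabilised (Z)-2-methoxyvinyllithium, which should add 1,2 to the ketone-type carbonyl next to the aryloxy-bearing carbon (the other carbonyl is deactivated as a vinylogous ester) as known for 3-alkoxy-4-alkylcyclobutenediones, and the new carbinol centre is racemic and disappears in step 13.

Step 13
Reactants: 22 macrocyclic hydroxycyclobutenone
Product: 25 O-benzyl ether of the target quinone, via dienylketene 23 (not isolated), via hydroquinone 24 (not isolated)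
Conditions: PhMe (degassed), 110 °C; then Ag2O, rt
Reagents that add atoms: none
Why: Heating opens the cyclobutenone by thermal 4π-conrotatory electrocyclic cleavage of the C(=O)–C(OH) bond, the hydroxyl rotating outward (torquoselectivity of a donor substituent) so that the methoxyvinyl group lies cis to the ketene in dienylketene 23; a thermal 6π-disrotatory electrocyclisation then joins the ketene carbon to the methoxy-bearing vinyl carbon, the cyclohexadienone enolises to hydroquinone 24, and Ag2O removes two hydrogens to give the quinone. The closest known reaction type is the Moore–Liebeskind ring expansion of squarate-derived 4-alkenyl-4-hydroxycyclobutenones to hydroquinones and quinones. The only ring closed is the six-membered carbocycle, by 6π electrocyclisation of a (Z)-dienylketene, while the 18-membered ring is untouched because its two atoms in the small ring are the C=C that is not cleaved. No stereocentre is created, the racemic carbinol centre of 22 is destroyed, and the enol ether geometry is lost on aromatisation. The step needs regiocontrol (methoxy next to the carbonyl flanked by the CH2CH2 arm) and chemoselective oxidation; the first is fixed by the connectivity of 22, since only the sp3 carbon–carbonyl bond can open and only the vinyl terminus can reach the ketene carbon, and the second by the low oxidation potential of the hydroquinone compared with the benzyl and aryl ethers.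

Step 14
Reactants: 25 O-benzyl quinone
Product: 27 target quinone CNP0332646.0, via hydroquinone 26 (not isolated)
Conditions: H2 (1 atm), 10% Pd/C, EtOAc, rt; filter; then Ag2O, MgSO4, rt
Reagents that add atoms: none
Why: Hydrogenolysis removes the O-benzyl group while reducing the quinone transiently to hydroquinone 26, which mild Ag2O oxidation should return to the quinone without touching the liberated mono-phenol.

**Compound list**

1 | 4-(benzyloxy)-3-hydroxybenzaldehyde | O=Cc1ccc(OCc2ccccc2)c(O)c1 | starting material
2 | [4-(2-hydroxyethyl)phenyl]boronic acid | OCCc1ccc(cc1)B(O)O | starting material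
3 | 4-(benzyloxy)-3-[4-(2-hydroxyethyl)phenoxy]benzaldehyde | O=Cc1ccc(OCc2ccccc2)c(Oc2ccc(CCO)cc2)c1 | intermediate
4 | 3-hydroxybenzyl alcohol | OCc1cccc(O)c1 | starting material
5 | (3-hydroxybenzyl)triphenylphosphonium bromide | [Br-].Oc1cccc(C[P+](c2ccccc2)(c2ccccc2)c2ccccc2)c1 | intermediate
6 | potassium 3-[(triphenylphosphoranylidene)methyl]phenolate (ylide, not isolated) | [K+].[O-]c1cccc(C=P(c2ccccc2)(c2ccccc2)c2ccccc2)c1 | intermediate
7 | 3-[2-[4-(benzyloxy)-3-[4-(2-hydroxyethyl)phenoxy]phenyl]ethenyl]phenol, E/Z mixture (geometry left unspecified) | Oc1cccc(C=Cc2ccc(OCc3ccccc3)c(Oc3ccc(CCO)cc3)c2)c1 | intermediate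
8 | 3-[2-[4-(benzyloxy)-3-[4-(2-hydroxyethyl)phenoxy]phenyl]ethyl]phenol | Oc1cccc(CCc2ccc(OCc3ccccc3)c(Oc3ccc(CCO)cc3)c2)c1 | intermediate
9 | 3-[2-[4-(benzyloxy)-3-[4-(2-bromoethyl)phenoxy]phenyl]ethyl]phenol | Oc1cccc(CCc2ccc(OCc3ccccc3)c(Oc3ccc(CCBr)cc3)c2)c1 | intermediate
10 | [3-[2-[4-(benzyloxy)-3-[4-(2-bromoethyl)phenoxy]phenyl]ethyl]phenoxy]triisopropylsilane | CC(C)[Si](Oc1cccc(CCc2ccc(OCc3ccccc3)c(Oc3ccc(CCBr)cc3)c2)c1)(C(C)C)C(C)C | intermediate
11 | diisopropyl squarate (3,4-diisopropoxycyclobut-3-ene-1,2-dione) | CC(C)OC1=C(OC(C)C)C(=O)C1=O | starting material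
12 | [2-[4-[2-(benzyloxy)-5-[2-[3-(triisopropylsilyloxy)phenyl]ethyl]phenoxy]phenyl]ethyl]magnesium bromide (not isolated) | CC(C)[Si](Oc1cccc(CCc2ccc(OCc3ccccc3)c(Oc3ccc(CC[Mg]Br)cc3)c2)c1)(C(C)C)C(C)C | intermediate
13 | 4-hydroxy-2,3-diisopropoxy-4-[2-[4-[2-(benzyloxy)-5-[2-[3-(triisopropylsilyloxy)phenyl]ethyl]phenoxy]phenyl]ethyl]cyclobut-2-en-1-one, racemic (not isolated) | CC(C)OC1=C(OC(C)C)C(O)(CCc2ccc(Oc3cc(CCc4cccc(O[Si](C(C)C)(C(C)C)C(C)C)c4)ccc3OCc3ccccc3)cc2)C1=O | intermediate
14 | 3-isopropoxy-4-[2-[4-[2-(benzyloxy)-5-[2-[3-(triisopropylsilyloxy)phenyl]ethyl]phenoxy]phenyl]ethyl]cyclobut-3-ene-1,2-dione | CC(C)OC1=C(CCc2ccc(Oc3cc(CCc4cccc(O[Si](C(C)C)(C(C)C)C(C)C)c4)ccc3OCc3ccccc3)cc2)C(=O)C1=O | intermediate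
15 | 3-hydroxy-4-[same arylethyl arm]cyclobut-3-ene-1,2-dione | OC1=C(CCc2ccc(Oc3cc(CCc4cccc(O[Si](C(C)C)(C(C)C)C(C)C)c4)ccc3OCc3ccccc3)cc2)C(=O)C1=O | intermediate
16 | 3-chloro-4-[same arylethyl arm]cyclobut-3-ene-1,2-dione | ClC1=C(CCc2ccc(Oc3cc(CCc4cccc(O[Si](C(C)C)(C(C)C)C(C)C)c4)ccc3OCc3ccccc3)cc2)C(=O)C1=O | intermediate
17 | macrocyclic cyclobut-3-ene-1,2-dione: C3 bonded to the ring-C oxygen, C4 to the ring-A CH2CH2 arm, 18-membered ring, OBn on ring B ortho to the diaryl ether oxygen | O=C1C(=O)C2=C1CCc1ccc(cc1)Oc1cc(ccc1OCc1ccccc1)CCc1cccc(c1)O2 | intermediate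
18 | methyl vinyl ether | COC=C | starting material
19 | 1,2-dibromo-1-methoxyethane, racemic (not isolated) | COC(Br)CBr | intermediate
20 | (Z)-1-bromo-2-methoxyethene | CO/C=C\Br | intermediate
21 | (Z)-(2-methoxyvinyl)lithium (not isolated) | CO/C=C\[Li] | intermediate
22 | macrocyclic 4-hydroxy-4-[(Z)-2-methoxyvinyl]cyclobut-2-en-1-one, racemic; carbinol carbon bonded to the aryloxy-bearing alkene carbon, remaining carbonyl next to the alkyl-bearing alkene carbon | CO/C=C\C1(O)C(=O)C2=C1Oc1cccc(c1)CCc1ccc(OCc3ccccc3)c(c1)Oc1ccc(CC2)cc1 | intermediate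
23 | macrocyclic dienylketene: ketene on the alkyl-bearing carbon, (Z)-enol with the methoxyvinyl group cis to the ketene-bearing carbon (not isolated) | CO/C=C\C(O)=C1/C(=C=O)CCc2ccc(cc2)Oc2cc(ccc2OCc2ccccc2)CCc2cccc(c2)O1 | intermediate
24 | macrocyclic 2-methoxyhydroquinone, O-benzyl on ring B (not isolated) | COc1cc(O)c2c(c1O)CCc1ccc(cc1)Oc1cc(ccc1OCc1ccccc1)CCc1cccc(c1)O2 | intermediate
25 | O-benzyl ether of the target quinone | COC1=CC(=O)C2=C(CCc3ccc(cc3)Oc3cc(ccc3OCc3ccccc3)CCc3cccc(c3)O2)C1=O | intermediate
26 | macrocyclic 2-methoxyhydroquinone with free ring-B phenol (not isolated) | COc1cc(O)c2c(c1O)CCc1ccc(cc1)Oc1cc(ccc1O)CCc1cccc(c1)O2 | intermediate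
27 | target quinone CNP0332646.0 (no stereocentre) | COC1=CC(=O)C2=C(CCc3ccc(cc3)Oc3cc(ccc3O)CCc3cccc(c3)O2)C1=O | target

**Step count and risks**

Total steps: 14. Longest linear sequence: 12 (steps 1, 3–10, 12–14).

Steps most likely to fail:

Step 10 (macrocyclisation). The phenoxide may be released faster than it cyclises, which leads to intermolecular acylation (oligomers), and fluoride or traces of hydroxide may consume the acid chloride first. The fallback separates activation, unmasking and ring closure, with an isolable active ester in place of the acid chloride; it sets out from 16 and returns at 17. Compound 16 is treated with pentafluorophenol and Et3N (CH2Cl2, 0 °C) to give the pentafluorophenyl vinylogous ester F1. HF·pyridine (THF, 0 °C) then removes the silyl group to give the free phenol active ester F2. Slow syringe-pump addition of F2 to Cs2CO3 in MeCN (1 mM, 40 °C) should close the ring by aryl-for-aryl transesterification, with pentafluorophenoxide as the leaving group and no fluoride present, to give 17.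

Step 12 (vinyllithium addition). The basic vinyllithium may attack the aryloxy-bearing ring carbon and expel the macrocyclic phenoxide (ring opening), and the tertiary β-methoxyallylic carbinol may ionise on work-up. The fallback takes the methoxy group out of the addition and ring expansion and introduces it last; it sets out from 17 and returns at 25. Vinylmagnesium bromide (THF, −78 °C) should give the robust 4-vinyl carbinol F3. Thermolysis (PhMe, 110 °C) should give the methoxy-free hydroquinone F4, which Ag2O oxidises in the same flask to the methoxy-free quinone F5. Zinc chloride-promoted conjugate addition of methanol to F5 (MeOH, ZnCl2, rt) should occur at the unsubstituted carbon β to the carbonyl that the aryloxy group does not deactivate, which is the required position, to give hydroquinone 24; Ag2O then gives 25.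

Step 13 (ring expansion and oxidation). Torquoselectivity may be lost in the ring opening, so that the hydroxyl rotates inward and the hydroxy ketene lactonises to a furanone, and the ring-closed dienone may lose methanol before it tautomerises. The fallback caps the hydroxyl and separates rearrangement from oxidation; it sets out from 22 and returns at 25. N-(Trimethylsilyl)imidazole (CH2Cl2, rt) converts 22 into the trimethylsilyl ether F6. Thermolysis (PhMe, 110 °C) should give the mono-silylated hydroquinone F7, in which no free hydroxyl is available to trap the ketene. Oxidative desilylation with PhI(OAc)2 (MeCN–H2O, 0 °C) gives 25.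

**Further compounds**

F1 | step 10 | 3-(pentafluorophenoxy)-4-[2-[4-[2-(benzyloxy)-5-[2-[3-(triisopropylsilyloxy)phenyl]ethyl]phenoxy]phenyl]ethyl]cyclobut-3-ene-1,2-dione | CC(C)[Si](Oc1cccc(CCc2ccc(OCc3ccccc3)c(Oc3ccc(CCC4=C(Oc5c(F)c(F)c(F)c(F)c5F)C(=O)C4=O)cc3)c2)c1)(C(C)C)C(C)C
F2 | step 10 | 3-(pentafluorophenoxy)-4-[2-[4-[2-(benzyloxy)-5-[2-(3-hydroxyphenyl)ethyl]phenoxy]phenyl]ethyl]cyclobut-3-ene-1,2-dione | Oc1cccc(CCc2ccc(OCc3ccccc3)c(Oc3ccc(CCC4=C(Oc5c(F)c(F)c(F)c(F)c5F)C(=O)C4=O)cc3)c2)c1
F3 | step 12 | macrocyclic 4-hydroxy-4-vinylcyclobut-2-en-1-one (racemic; vinyl analogue of 22) | C=CC1(O)C(=O)C2=C1Oc1cccc(c1)CCc1ccc(OCc3ccccc3)c(c1)Oc1ccc(CC2)cc1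
F4 | step 12 | macrocyclic hydroquinone lacking the methoxy group (O-benzyl on ring B) | Oc1ccc(O)c2c1CCc1ccc(cc1)Oc1cc(ccc1OCc1ccccc1)CCc1cccc(c1)O2
F5 | step 12 | macrocyclic quinone lacking the methoxy group (O-benzyl on ring B) | O=C1C=CC(=O)C2=C1CCc1ccc(cc1)Oc1cc(ccc1OCc1ccccc1)CCc1cccc(c1)O2
F6 | step 13 | trimethylsilyl ether of 22 (racemic) | CO/C=C\C1(O[Si](C)(C)C)C(=O)C2=C1Oc1cccc(c1)CCc1ccc(OCc3ccccc3)c(c1)Oc1ccc(CC2)cc1
F7 | step 13 | mono-trimethylsilyl ether of hydroquinone 24 (silyl on the oxygen next to the CH position) | COc1cc(O[Si](C)(C)C)c2c(c1O)CCc1ccc(cc1)Oc1cc(ccc1OCc1ccccc1)CCc1cccc(c1)O2
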